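**Retrosynthetic overview**
- Target ⇐ C3-methylation of the nor-ketone; both α-methyl centres end in the thermodynamic all-trans array.
- The six- and five-membered rings are formed together, in one intramolecular Diels–Alder reaction of a linear (E,E,E)-tetraenyl keto acid (trans-hydrindane, four stereocentres set from one).
- Keto acid ⇐ C–O bond formation: gold-catalysed δ-hydration of a 2-en-4-ynoic acid. The rigid alkyne keeps diene and dienophile apart until the ketone oxygen is installed.
- Enynoic acid ⇐ Sonogashira union of a triene-yne with (E)-2-ethyl-3-iodoacrylic acid (from diethyl ethylmalonate and iodoform).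
- Triene-yne ⇐ Wittig/HWE extension of an enynal ⇐ chirality transfer from (R)-but-3-yn-2-ol (allenylindium addition to 3-ethoxymethacrolein, then transposition).

Assumption: the given SMILES is the natural enantiomer, and ylide 7 is taken as a catalogue reagent (otherwise one step from propyltriphenylphosphonium bromide and ethyl formate).

**Step 1**
Reactants: 1 (R)-but-3-yn-2-ol
Product: 2 (R)-but-3-yn-2-yl methanesulfonate
Conditions: MsCl (1.2 equiv), Et3N (1.5 equiv), CH2Cl2, −78 → 0 °C
Reagents that add atoms: methanesulfonyl chloride CS(=O)(=O)Cl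
Why: O-sulfonylation of a secondary propargylic alcohol leaves the C–O bond untouched, so the R configuration is retained.

**Step 2**
Reactants: 2 (R)-but-3-yn-2-yl methanesulfonate; 3 (E)-3-ethoxy-2-methylprop-2-enal
Product: 6 (2E,4R)-2,4-dimethylhex-2-en-5-ynal, via allenylindium reagent 4 (not isolated), via hydroxy enol ether 5 (not isolated)
Conditions: PdCl2(dppf) (5 mol %), InI (1.5 equiv), THF/DMPU 3:1, 23 °C; then 1 M HCl, THF, 0 °C
Reagents that add atoms: water O
Why: Marshall propargylation: zerovalent palladium ionises 2 by anti SN2' attack, InI transmetalates with retention to (aS)-allenylindium 4, and 4 adds to the aldehyde through a closed SE2' transition state, so the new C–C bond forms anti to the departed mesylate and C4 of 6 is R; the acid work-up then collapses β-hydroxy enol ether 5 by allylic transposition to the (E)-enal, which erases the carbinol centre.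

**Step 3**
Reactants: 6 (2E,4R)-2,4-dimethylhex-2-en-5-ynal; 7 2-(triphenylphosphoranylidene)butanal
Product: 8 (2E,4E,6R)-2-ethyl-4,6-dimethylocta-2,4-dien-7-ynal
Conditions: 7 (1.3 equiv), toluene, 90 °C
Reagents that add atoms: none
Why: Wittig olefination with a formyl-stabilised ylide is E-selective for the trisubstituted enal and runs under neutral conditions that leave the C6 stereocentre alone.

**Step 4**
Reactants: 8 (2E,4E,6R)-2-ethyl-4,6-dimethylocta-2,4-dien-7-ynal; 9 diethyl benzylphosphonate
Product: 11 [(1E,3E,5E,7R)-3-ethyl-5,7-dimethylnona-1,3,5-trien-8-yn-1-yl]benzene, via sodium phosphonate carbanion 10 (not isolated)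
Conditions: 9 (1.2 equiv), NaN(SiMe3)2 (1.15 equiv), THF, −78 °C; then 8, −78 → 0 °C
Reagents that add atoms: none
Why: Horner–Wadsworth–Emmons olefination with the benzylphosphonate anion gives the (E)-styryl alkene, and carbonyl addition at −78 °C outruns deprotonation at C6.

**Step 5**
Reactants: 12 diethyl 2-ethylpropanedioate; 13 triiodomethane
Product: 15 diethyl 2-(diiodomethyl)-2-ethylpropanedioate, via sodium malonate enolate 14 (not isolated)
Conditions: NaH (1.1 equiv), Et2O, 35 °C; then CHI3 (1.0 equiv), 35 °C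
Reagents that add atoms: none
Why: C-alkylation of the malonate enolate by iodoform installs the CHI2 group, as is well established for the methyl homologue.

**Step 6**
Reactants: 15 diethyl 2-(diiodomethyl)-2-ethylpropanedioate
Product: 17 (2E)-2-ethyl-3-iodoprop-2-enoic acid, via dipotassium dicarboxylate 16 (not isolated)
Conditions: KOH (4 equiv), EtOH/H2O 3:1, 80 °C; then 6 M HCl to pH 1
Reagents that add atoms: potassium hydroxide [K+].[OH-]
Why: Saponification followed by decarboxylative elimination of iodide gives the thermodynamically preferred (E)-β-iodoacrylic acid, with iodine trans to CO2H.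

**Step 7**
Reactants: 11 [(1E,3E,5E,7R)-3-ethyl-5,7-dimethylnona-1,3,5-trien-8-yn-1-yl]benzene; 17 (2E)-2-ethyl-3-iodoprop-2-enoic acid
Product: 18 (2E,6R,7E,9E,11E)-2,10-diethyl-6,8-dimethyl-12-phenyldodeca-2,7,9,11-tetraen-4-ynoic acid
Conditions: PdCl2(PPh3)2 (3 mol %), CuI (6 mol %), Et3N (4 equiv), THF, 0 → 23 °C; cold dilute acid wash
Reagents that add atoms: none
Why: Sonogashira coupling retains the (E)-vinyl iodide geometry, the acid travels as its ammonium carboxylate (which lowers the acidity of C6–H), and the linear C4≡C5 unit makes a premature cycloaddition geometrically impossible.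

**Step 8**
Reactants: 18 (2E,6R,7E,9E,11E)-2,10-diethyl-6,8-dimethyl-12-phenyldodeca-2,7,9,11-tetraen-4-ynoic acid
Product: 20 (1R,3aR,4S,5R,7aS)-4,5-diethyl-1,7-dimethyl-2-oxo-5-[(E)-2-phenylethenyl]-2,3,3a,4,5,7a-hexahydro-1H-indene-4-carboxylic acid, via linear keto acid 19 (not isolated)
Conditions: Ph3PAuNTf2 (3 mol %), 1,4-dioxane/H2O 10:1, 45 °C, dark; filter through silica; toluene, BHT, 80 °C
Reagents that add atoms: water O
Why: Proposed new method: a tandem gold-catalysed alkyne hydration / intramolecular Diels–Alder reaction in which C–O bond formation is the trigger — the cationic monovalent gold centre activates C4≡C5, water attacks C5 (the δ-carbon, favoured by the vinylogous Michael polarisation of the 2-en-4-ynoic acid and by its alkyl substituent, while the (E)-acid cannot lactonise onto the alkyne), protodeauration and tautomerisation give ketone 19, and only then can the chain fold so that the (E)-enoic acid reaches the (E,E)-diene; the cycloaddition passes through the tether-exo, carboxyl-endo transition state with C6–H eclipsing the C8 methyl (allylic 1,3-strain), so the one purchased stereocentre sets C7a, C3a, C4 and C5 of the trans-hydrindane; the closest known reactions are the gold-catalysed hydration of alkynoates to β-keto esters and thermal intramolecular Diels–Alder reactions of 1,6,8-nonatrienoates.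

**Step 9**
Reactants: 20 (1R,3aR,4S,5R,7aS)-4,5-diethyl-1,7-dimethyl-2-oxo-5-[(E)-2-phenylethenyl]-2,3,3a,4,5,7a-hexahydro-1H-indene-4-carboxylic acid
Product: 22 dinorspiculoic acid A, via dilithium enolate carboxylate 21 (not isolated)
Conditions: LiN(i-Pr)2 (2.3 equiv), THF, −78 °C; MeI (1.3 equiv), −78 → −40 °C; MeOH, 23 °C; 1 M HCl
Reagents that add atoms: iodomethane CI
Why: Kinetic enolate alkylation: lithium diisopropylamide deprotonates the less hindered C3 methylene of the carboxylate, MeI enters anti to the C4 quaternary carbon, and the methoxide formed on the MeOH quench equilibrates C1 and C3 to the all-trans (thermodynamic, natural) ketone.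

**Compound list**
1 | (R)-but-3-yn-2-ol | C[C@@H](O)C#C | starting material
2 | (R)-but-3-yn-2-yl methanesulfonate | C[C@@H](OS(C)(=O)=O)C#C | intermediate
3 | (E)-3-ethoxy-2-methylprop-2-enal (3-ethoxymethacrolein) | CCO/C=C(\C)C=O | starting material
4 | [(aS)-buta-1,2-dien-1-yl]indium iodide methanesulfonate (trivalent indium) | [H]C(C)=[C@]=C([H])[In](I)OS(C)(=O)=O | intermediate
5 | (1E,3S,4S)-1-ethoxy-2,4-dimethylhex-1-en-5-yn-3-ol (major anti adduct; C3 is lost in the same step) | CCO/C=C(\C)[C@@H](O)[C@@H](C)C#C | intermediate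
6 | (2E,4R)-2,4-dimethylhex-2-en-5-ynal | O=C/C(C)=C/[C@@H](C)C#C | intermediate
7 | 2-(triphenylphosphoranylidene)butanal | CCC(C=O)=P(c1ccccc1)(c1ccccc1)c1ccccc1 | starting material
8 | (2E,4E,6R)-2-ethyl-4,6-dimethylocta-2,4-dien-7-ynal | O=C/C(CC)=C/C(C)=C/[C@@H](C)C#C | intermediate
9 | diethyl benzylphosphonate | CCOP(=O)(Cc1ccccc1)OCC | starting material
10 | sodium (diethoxyphosphoryl)(phenyl)methanide | CCOP(=O)(OCC)[CH-]c1ccccc1.[Na+] | intermediate
11 | [(1E,3E,5E,7R)-3-ethyl-5,7-dimethylnona-1,3,5-trien-8-yn-1-yl]benzene | c1ccccc1/C=C/C(CC)=C/C(C)=C/[C@@H](C)C#C | intermediate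
12 | diethyl 2-ethylpropanedioate (diethyl ethylmalonate) | CCOC(=O)C(CC)C(=O)OCC | starting material
13 | triiodomethane (iodoform) | IC(I)I | starting material
14 | sodium enolate of diethyl 2-ethylpropanedioate | CCOC(=O)[C-](CC)C(=O)OCC.[Na+] | intermediate
15 | diethyl 2-(diiodomethyl)-2-ethylpropanedioate | CCOC(=O)C(CC)(C(I)I)C(=O)OCC | intermediate
16 | dipotassium 2-(diiodomethyl)-2-ethylpropanedioate | [K+].[K+].[O-]C(=O)C(CC)(C(I)I)C([O-])=O | intermediate
17 | (2E)-2-ethyl-3-iodoprop-2-enoic acid | I/C=C(CC)/C(=O)O | intermediate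
18 | (2E,6R,7E,9E,11E)-2,10-diethyl-6,8-dimethyl-12-phenyldodeca-2,7,9,11-tetraen-4-ynoic acid | c1ccccc1/C=C/C(CC)=C/C(C)=C/[C@@H](C)C#C/C=C(CC)/C(=O)O | intermediate
19 | (2E,6R,7E,9E,11E)-2,10-diethyl-6,8-dimethyl-5-oxo-12-phenyldodeca-2,7,9,11-tetraenoic acid | c1ccccc1/C=C/C(CC)=C/C(C)=C/[C@@H](C)C(=O)C/C=C(CC)/C(=O)O | intermediate
20 | (1R,3aR,4S,5R,7aS)-4,5-diethyl-1,7-dimethyl-2-oxo-5-[(E)-2-phenylethenyl]-2,3,3a,4,5,7a-hexahydro-1H-indene-4-carboxylic acid | CC[C@@]1(/C=C/c2ccccc2)C=C(C)[C@H]2[C@@H](CC(=O)[C@@H]2C)[C@]1(CC)C(=O)O | intermediate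
21 | dilithium salt of 20 (C2–C3 enolate and carboxylate) | [Li+].[Li+].CC[C@@]1(/C=C/c2ccccc2)C=C(C)[C@H]2[C@@H](C=C([O-])[C@@H]2C)[C@]1(CC)C([O-])=O | intermediate
22 | dinorspiculoic acid A, (1R,3R,3aS,4S,5R,7aS)-4,5-diethyl-1,3,7-trimethyl-2-oxo-5-[(E)-2-phenylethenyl]-2,3,3a,4,5,7a-hexahydro-1H-indene-4-carboxylic acid | CC[C@@]1(/C=C/c2ccccc2)C=C(C)[C@H]2[C@@H]([C@@H](C)C(=O)[C@@H]2C)[C@]1(CC)C(=O)O | target

**Step count**
Total: 9 steps. Longest linear sequence: 7 steps (1, 2, 3, 4, 7, 8, 9).

**Three steps most likely to fail**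

Step 8 (the proposed new step). Possible failures are attack of water at C4, gold-triggered side reactions of the triene, loss of configuration at C6 in ketone 19 before it cyclises, or a poor trans/cis ring-fusion ratio. The fallback uses known chemistry and replaces π-acid hydration by nucleophilic amine addition and hydrolysis. It sets out from 18, which is esterified with 2-(trimethylsilyl)ethanol (DCC, DMAP, CH2Cl2, 0 °C) to the 2-(trimethylsilyl)ethyl enynoate F1. Morpholine (MeCN, 23–40 °C) adds in a 1,6-aza-Michael reaction to give the 5-morpholino dienoate F2. Aqueous AcOH/THF hydrolyses this to the linear keto ester F3, which cyclises on warming in toluene (80 °C) to the bicyclic 2-(trimethylsilyl)ethyl ester F4. Bu4NF in THF cleaves the ester, and the route is rejoined at 20.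

Step 2. The aldehyde of 3 is a vinylogous ester and may add the allenylindium sluggishly, and the transposition must not epimerise C4. The fallback sets out from 2 and adds the same reagent 4 to methacrolein, a plain enal of the usual substrate class, to give (3S,4S)-2,4-dimethylhex-1-en-5-yn-3-ol F5. A Ph3SiOReO3-catalysed 1,3-transposition of the allylic alcohol (Et2O, 0 °C) gives the primary alcohol (2E,4R)-2,4-dimethylhex-2-en-5-yn-1-ol F6, and MnO2 (CH2Cl2, 23 °C) oxidises this to 6, where the route is rejoined.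

Step 9. Deprotonation may not be fully selective for C3, and double methylation is possible. The fallback sets out from 20: the kinetic dianion (lithium diisopropylamide, THF, −78 °C) is trapped with N,N-dimethylmethyleneiminium iodide to give the C3 Mannich base F7. Quaternisation with MeI and elimination with NaHCO3 give the 3-methylidene ketone F8. Conjugate reduction with [(Ph3P)CuH]6 (benzene, 23 °C) and methoxide equilibration then deliver 22, where the route is rejoined.

**Further compounds**
F1 | step 8 | 2-(trimethylsilyl)ethyl (2E,6R,7E,9E,11E)-2,10-diethyl-6,8-dimethyl-12-phenyldodeca-2,7,9,11-tetraen-4-ynoate | c1ccccc1/C=C/C(CC)=C/C(C)=C/[C@@H](C)C#C/C=C(CC)/C(=O)OCC[Si](C)(C)C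
F2 | step 8 | 2-(trimethylsilyl)ethyl (2E,6R,7E,9E,11E)-2,10-diethyl-6,8-dimethyl-5-(morpholin-4-yl)-12-phenyldodeca-2,4,7,9,11-pentaenoate (C4=C5 geometry not defined) | c1ccccc1/C=C/C(CC)=C/C(C)=C/[C@@H](C)C(N1CCOCC1)=C/C=C(CC)/C(=O)OCC[Si](C)(C)C
F3 | step 8 | 2-(trimethylsilyl)ethyl (2E,6R,7E,9E,11E)-2,10-diethyl-6,8-dimethyl-5-oxo-12-phenyldodeca-2,7,9,11-tetraenoate | c1ccccc1/C=C/C(CC)=C/C(C)=C/[C@@H](C)C(=O)C/C=C(CC)/C(=O)OCC[Si](C)(C)C
F4 | step 8 | 2-(trimethylsilyl)ethyl ester of acid 20 | CC[C@@]1(/C=C/c2ccccc2)C=C(C)[C@H]2[C@@H](CC(=O)[C@@H]2C)[C@]1(CC)C(=O)OCC[Si](C)(C)C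
F5 | step 2 | (3S,4S)-2,4-dimethylhex-1-en-5-yn-3-ol | C=C(C)[C@@H](O)[C@@H](C)C#C
F6 | step 2 | (2E,4R)-2,4-dimethylhex-2-en-5-yn-1-ol | OC/C(C)=C/[C@@H](C)C#C
F7 | step 9 | 3-[(dimethylamino)methyl] derivative of acid 20 (C3 epimers) | CC[C@@]1(/C=C/c2ccccc2)C=C(C)[C@H]2[C@@H](C(CN(C)C)C(=O)[C@@H]2C)[C@]1(CC)C(=O)O
F8 | step 9 | 3-methylidene derivative of acid 20 | CC[C@@]1(/C=C/c2ccccc2)C=C(C)[C@H]2[C@@H](C(=C)C(=O)[C@@H]2C)[C@]1(CC)C(=O)O
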